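- Raising the temperature from 25 °C to 75 °C multiplies K, the equilibrium constant of L + J ⇌ L.J, by 0.0218, taking it from 24.0 /M to 0.524 /M, so we follow one quantity through the hot flask, eta.

| flask | E | D | temperature | time |
|---|---|---|---|---|
| beta | 29 mM | 26.1 mM | 25 °C | 6.0 min |
| eta | 29 mM | 26.1 mM | 75 °C | 6.0 min |
| epsilon | 29 mM | 26.1 mM | 50 °C | 6.0 min |

    E ⇌ L (K1 = 1.4, k1 = 0.274 /min, Ea1 = 75.0 kJ/mol, ΔH1 = −47.0 kJ/mol)
    D → J (k2 = 0.507 /min, Ea2 = 88.0 kJ/mol)
    L + J ⇌ L.J (K3 = 24 /M, k3 = 158 /M/min, Ea3 = 40.0 kJ/mol, ΔH3 = −66.0 kJ/mol)
    (constants at 25 °C)

- all constants are for 25 °C and move with temperature by the activation energies and enthalpies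

- the flask that comes out highest in amount of L.J, in percent of the E charged, or "all alike" when all lie within 1.5 percentage points (beta / eta / epsilon / all alike)
- L.J at the end, in percent of the E charged, beta
- L.J at the end, in percent of the E charged, eta
- L.J at the end, in percent of the E charged, epsilon

- Our quantity is the pairing ratio r, the L.J standing per free L once the D charge has become J and the binding step is balanced; it is K times the D charge, in eta 1.37%.
- Has D become J in eta? Integrating the first-order loss of D gives a fraction left of exp(−kt). In eta k is 160 times its value in the coldest flask, so the half-life is 0.501 s, and the run holds 719 half-lives.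
- Our first way is balance. Since ln K moves in proportion to the enthalpy, the constant of E ⇌ L falls from 1.4 to 0.0920. Free L is then 8.42% of the E charged, and multiplying by r gives L.J at 0.115% in eta.
- Our second way integrates the forward binding rate. Scaling the activation energy likewise gives a forward constant of 1600 /M/min. Holding L and J steady for the whole time gives 2115% of the E charged in eta, though the D charge allows 90.0%.
- The second way is the one that cheats. The lifetime of L.J against its reverse step in eta is 0.0196 s, far shorter than the run, and the forward lifetime of E in eta, 2.84 s, is shorter too. So eta stands under thermodynamic control, and we keep the first way.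
- In the cold flask, beta, the closed form leaves 4.77% of D at the end. The same product gives 36.5%, but it treats L and J as if L.J took none of them, so we read it as a high mark. That mark stands above our eta figure, but a high mark does not place beta above eta, and we leave epsilon unreckoned, so our reckoning names no flask as highest.
- The forecast names beta as highest, with 19% for beta, 1.87% for epsilon and 0.115% for eta, and it reasons: “The exothermic equilibria favour the cold flask.”
- The simulation gives beta as highest, with 19.2% for beta, 1.87% for epsilon and 0.115% for eta.
- In eta, the main reason for the small answer is the reverse step, L.J to L + J. With that step struck out, the run climbs from 0.115% to 89.0%, close to the 90.0% that the D charge allows. With the step in place, the L of 8.41% at 6.00 min times r gives 0.115%.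
- Take the eta flask with 100 mM of D, which is 3.45 equiv: r becomes 5.24%, and with our free L share the reckoning gives 0.441%. The simulation gives 0.439%.

(Its constants come from no measurement.)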